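A direct plan would esterify one phenol of 1-(2,6-dihydroxy-4-methoxyphenyl)ethan-1-one A2 with tetratriacontanoic acid A1 to give aryl ester A3, would shift the acyl group from oxygen to the acetyl carbon (Baker–Venkataraman rearrangement) to give 1,3-diketone A4, and would close the pyranone at O1–C2 by acid cyclodehydration.
Its two weakest steps would be these. The mono-esterification would have to stop after one of two equivalent phenols, so an excess of A2 and a separation of waxy mono- and diester would be needed. The acyl shift would require enolisation of the acetyl CH3 next to a free acidic phenol and an enolisable ester α-CH2, so ester cleavage, Claisen self-condensation and stalling of a poorly soluble C34 ester would compete.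

**Strategy.** The route reverses the order of ring construction: the 4-pyranone (O1, C2–C4, C4a, C8a) is made first, and ring A is annulated last onto the pyranone C=C bond that becomes C4a–C8a. The key step is a photo-Wolff/ketene–alkyne [2+2]/4π-opening/6π-electrocyclisation cascade (Danheiser benzannulation) of a 4-pyranon-2-yl diazomethyl ketone with methoxyacetylene. It exploits the fact that ring A is a resorcinol monomethyl ether with C6 and C8 unsubstituted: in one operation C8–C8a, C5–C6, C7–C8 and C4a–C5 are formed, with O5 free and O7 methylated by construction. No phenol has to be mono-acylated and no acyl group shifted, because no preformed phloroglucinol ring is used.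

Key step: step 6

Remark: the target has no stereocentre, and the substituent on C2 is taken as unbranched tritriacontyl (33 carbons).

**Step 1**
Reactants: 1 1-bromodocosane; 2 1,10-dibromodecane
Product: 4 1-bromodotriacontane, via docosylmagnesium bromide 3 (not isolated)
Conditions: 1, Mg (1.2 equiv), THF, 55 °C; added over 2 h to 2 (4 equiv), Li2CuCl4 (3 mol %), THF, −10 °C → rt; aq. NH4Cl; excess 2 removed by trituration with cold acetone, recrystallisation (heptane)
Reagents that add atoms: none
Why: The Li2CuCl4-catalysed coupling of a primary alkyl Grignard reagent with a primary alkyl bromide (Kochi coupling) is fast below room temperature, and slow addition of 3 to a fourfold excess of the symmetrical dibromide 2 should hold back the second coupling, so that the C22 and C10 pieces give the C32 bromide whose remaining C–Br bond is the handle for step 2.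

**Step 2**
Reactants: 4 1-bromodotriacontane; 5 pentane-2,4-dione
Product: 7 heptatriacontane-2,4-dione, via dilithiated pentane-2,4-dione 6 (not isolated)
Conditions: 5 (1.3 equiv), LiN(i-Pr)2 (2.7 equiv), THF, 0 °C; 4 (1.0 equiv, warm THF solution), DMPU, 0 → 40 °C; 1 M HCl
Reagents that add atoms: none
Why: Double deprotonation of the β-diketone gives a dianion whose terminal, last-formed carbanion is alkylated selectively by a primary bromide (γ-alkylation of a 1,3-diketone dianion), which completes the C33 chain and installs the carbons that become C2, C3, C4 and C4a, while inert hydrocarbon by-products of step 1 are separated from the polar, chelating diketone at this stage.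

**Step 3**
Reactants: 7 heptatriacontane-2,4-dione; 8 diethyl oxalate
Product: 11 4-oxo-6-tritriacontyl-4H-pyran-2-carboxylic acid, via ethyl 2,4,6-trioxononatriacontanoate 9 (not isolated), via ethyl 4-oxo-6-tritriacontyl-4H-pyran-2-carboxylate 10 (not isolated)
Conditions: 8 (1.5 equiv), NaOEt (2.5 equiv), PhMe–EtOH, 60 °C; then AcOH–conc. HCl (3:1), 100 °C
Reagents that add atoms: water, O
Why: The reversible Claisen condensation with diethyl oxalate should take place at the terminal CH3 (the central CH2 is blocked as the enolate and the chain CH2 is more hindered), and hot acid then cyclodehydrates the 2,4,6-triketo ester to the 4-pyranone and hydrolyses the ester without exposing the base-sensitive ring to hydroxide, as in the classical chelidonic acid synthesis.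

**Step 4**
Reactants: 11 4-oxo-6-tritriacontyl-4H-pyran-2-carboxylic acid
Product: 13 2-(2-diazoacetyl)-6-tritriacontyl-4H-pyran-4-one, via mixed carbonic anhydride 12 (not isolated)
Conditions: ClCO2Et (1.1 equiv), Et3N (1.1 equiv), THF–CH2Cl2, 0 °C; Me3SiCHN2 (2 equiv, 2 M in hexanes), MeCN, 0 °C → rt, dark; AcOH quench
Reagents that add atoms: (trimethylsilyl)diazomethane, C[Si](C)(C)C=[N+]=[N-]
Why: Activation of the acid as its mixed carbonic anhydride and C-acylation of (trimethylsilyl)diazomethane, with transfer of the silyl group to the departing ethyl carbonate, is the Arndt–Eistert-type preparation of α-diazo ketones under non-acidic conditions that should leave the vinylogous ester of the pyranone untouched.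

**Step 5**
Reactants: 14 2-chloro-1,1-dimethoxyethane
Product: 16 methoxyethyne, via sodium methoxyethynide 15 (not isolated)
Conditions: NaNH2 (3.1 equiv), liq. NH3, −35 °C; NH3 evaporated; cold sat. aq. NaCl, −20 °C; distilled into a −78 °C trap, kept as a solution in ClCH2CH2Cl
Reagents that add atoms: none
Why: Sodium amide effects a twofold β-elimination (of methanol, then of HCl) from the chloroacetal and holds the product as its sodium acetylide until the ammonia is gone, so that mild hydrolysis releases the volatile ynol ether, which is distilled directly.

**Step 6**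
Reactants: 13 2-(2-diazoacetyl)-6-tritriacontyl-4H-pyran-4-one; 16 methoxyethyne
Product: 21 5-hydroxy-7-methoxy-2-tritriacontyl-4H-chromen-4-one, via pyranonylketene 17 (not isolated), via methoxycyclobutenone 18 (not isolated), via dienylketene 19 (not isolated), via 4aH-chromene-4,5-dione 20 (not isolated)
Conditions: 16 (3 equiv), hν (365 nm LEDs), ClCH2CH2Cl, 20 °C, sealed Pyrex; excess 16 vented; 80 °C
Reagents that add atoms: none
Why: Proposed new method: long-wave excitation of the diazo ketone expels N2 with 1,2-shift of the pyranon-2-yl group (photo-Wolff rearrangement) to give ketene 17, whose electrophilic carbonyl carbon is attacked by the nucleophilic CH terminus of the ynol ether, so that the [2+2] cycloaddition can only give the 3-methoxy-4-pyranonyl cyclobutenone 18. Heating opens 18 by reversible 4π-electrocyclic cleavage of the bond between the two former ketene carbons to dienylketene 19, and the isomer that holds the pyranone cis to the ketene closes ring A by a 6π-electrocyclisation in which the ketene carbon bonds to pyranone C3 (the C4a–C5 bond, a closure at carbon), after which dienone 20 enolises to the phenol. The closest known reaction type is the Danheiser benzannulation in its photochemical variant, in which aryl, heteroaryl and alkenyl diazomethyl ketones combine with alkoxy- or siloxyalkynes to give fused resorcinol monoethers; annulation onto the C=C bond of a 4-pyranone, which has less aromatic stabilisation to give up than those rings, has not been described. The transient sp3 centres of 18 and 20 are formed as racemates and are lost again, so no stereocentre has to be controlled. The step needs regiocontrol, which the polarisation of the ynol ether secures (the ketene carbonyl carbon becomes C5 with its free OH, chelated to the C4 carbonyl and therefore a poor trap for unreacted ketene, and the methoxy-bearing carbon becomes C7), and it needs excitation of the diazo ketone in preference to the pyranone, which 365 nm light should secure because the pyranone π–π* band lies at much shorter wavelength.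

**Compound list**

1 | 1-bromodocosane | CCCCCCCCCCCCCCCCCCCCCCBr | starting material
2 | 1,10-dibromodecane | BrCCCCCCCCCCBr | starting material
3 | docosylmagnesium bromide | CCCCCCCCCCCCCCCCCCCCCC[Mg]Br | intermediate
4 | 1-bromodotriacontane | CCCCCCCCCCCCCCCCCCCCCCCCCCCCCCCCBr | intermediate
5 | pentane-2,4-dione | CC(=O)CC(C)=O | starting material
6 | dilithiated pentane-2,4-dione (dilithium dianion, bis-enolate form) | C=C(O[Li])C=C(C)O[Li] | intermediate
7 | heptatriacontane-2,4-dione | CCCCCCCCCCCCCCCCCCCCCCCCCCCCCCCCCC(=O)CC(C)=O | intermediate
8 | diethyl oxalate | CCOC(=O)C(=O)OCC | starting material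
9 | ethyl 2,4,6-trioxononatriacontanoate | CCCCCCCCCCCCCCCCCCCCCCCCCCCCCCCCCC(=O)CC(=O)CC(=O)C(=O)OCC | intermediate
10 | ethyl 4-oxo-6-tritriacontyl-4H-pyran-2-carboxylate | CCCCCCCCCCCCCCCCCCCCCCCCCCCCCCCCCC1=CC(=O)C=C(C(=O)OCC)O1 | intermediate
11 | 4-oxo-6-tritriacontyl-4H-pyran-2-carboxylic acid | CCCCCCCCCCCCCCCCCCCCCCCCCCCCCCCCCC1=CC(=O)C=C(C(=O)O)O1 | intermediate
12 | ethyl (4-oxo-6-tritriacontyl-4H-pyran-2-carbonyl) carbonate (mixed carbonic anhydride) | CCCCCCCCCCCCCCCCCCCCCCCCCCCCCCCCCC1=CC(=O)C=C(C(=O)OC(=O)OCC)O1 | intermediate
13 | 2-(2-diazoacetyl)-6-tritriacontyl-4H-pyran-4-one | CCCCCCCCCCCCCCCCCCCCCCCCCCCCCCCCCC1=CC(=O)C=C(C(=O)C=[N+]=[N-])O1 | intermediate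
14 | 2-chloro-1,1-dimethoxyethane | COC(CCl)OC | starting material
15 | sodium methoxyethynide | COC#C[Na] | intermediate
16 | methoxyethyne (methoxyacetylene) | COC#C | intermediate
17 | 2-(4-oxo-6-tritriacontyl-4H-pyran-2-yl)ethen-1-one (pyranonylketene) | CCCCCCCCCCCCCCCCCCCCCCCCCCCCCCCCCC1=CC(=O)C=C(C=C=O)O1 | intermediate
18 | 3-methoxy-4-(4-oxo-6-tritriacontyl-4H-pyran-2-yl)cyclobut-2-en-1-one (racemic) | CCCCCCCCCCCCCCCCCCCCCCCCCCCCCCCCCC1=CC(=O)C=C(C2C(=O)C=C2OC)O1 | intermediate
19 | (3E)-3-methoxy-4-(4-oxo-6-tritriacontyl-4H-pyran-2-yl)buta-1,3-dien-1-one (dienylketene) | CCCCCCCCCCCCCCCCCCCCCCCCCCCCCCCCCC1=CC(=O)C=C(/C=C(OC)\C=C=O)O1 | intermediate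
20 | 7-methoxy-2-tritriacontyl-4aH-chromene-4,5-dione (racemic) | CCCCCCCCCCCCCCCCCCCCCCCCCCCCCCCCCC1=CC(=O)C2C(=O)C=C(OC)C=C2O1 | intermediate
21 | 5-hydroxy-7-methoxy-2-tritriacontyl-4H-chromen-4-one | CCCCCCCCCCCCCCCCCCCCCCCCCCCCCCCCCc1cc(=O)c2c(O)cc(OC)cc2o1 | target

**Summary**

Total step count: 6. Longest linear sequence: 5 steps (1, 2, 3, 4, 6); step 5 prepares the two-carbon partner.

Steps most likely to fail:

1. Step 6 (proposed new method). The pyranone chromophore may photoisomerise in competition with the Wolff rearrangement, the ketene or the ynol ether may oligomerise before the [2+2] step, or the dienylketene may re-close to the cyclobutenone without closing onto the electron-poor pyranone C=C bond. The fallback uses known chemistry, sets out from 4 and returns at 21; ring A would be bought in place of built. Commercial 5,7-dihydroxy-2-methyl-4H-chromen-4-one would be methylated at both oxygens (Me2SO4, K2CO3, acetone, reflux) to 5,7-dimethoxy-2-methyl-4H-chromen-4-one F1. F1 would be deprotonated at the 2-methyl group with LiN(i-Pr)2 (THF, −78 °C) and the vinylogous enolate alkylated in the same flask with 1-bromodotriacontane 4 (−78 → 35 °C) to give 5,7-dimethoxy-2-tritriacontyl-4H-chromen-4-one F2. BCl3 (CH2Cl2, −78 → 0 °C), which chelates between O5 and the C4 carbonyl, would then cleave only the peri methyl ether of F2 to give target 21.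

2. Step 3. The oxalyl Claisen condensation may acylate the chain CH2 as well as the CH3 group, ethoxide may cleave the diketone by retro-Claisen reaction at 60 °C, or hydrolysis of the poorly soluble ester may remain incomplete. The fallback sets out from 4 and returns at 11; the chain would be attached after the pyranone has been formed. 6-Methyl-4-oxo-4H-pyran-2-carboxylic acid F3 (commercial; otherwise from 5 and 8 under the conditions of step 3, where the symmetrical diketone raises no regiochemical question) would be converted with LiN(i-Pr)2 (2.2 equiv, THF–DMPU, −78 °C) into its carboxylate–dienolate dianion. Alkylation at the 6-methyl carbon with 4 (−78 → 35 °C) should give acid 11 directly.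

3. Step 1. Coupling at both ends of the dibromide and homo-coupling of the Grignard reagent may give waxy hydrocarbons that co-crystallise with the bromide. The fallback sets out from 1 through Grignard reagent 3 and returns at 4. Reagent 3 would be coupled under the same Li2CuCl4 catalysis with commercial 10-bromodecan-1-ol, whose hydroxyl group is first deprotonated with MeMgCl, to give dotriacontan-1-ol F4. The polar alcohol can be freed from hydrocarbons by chromatography or crystallisation, and HBr in AcOH (100 °C) would convert F4 into bromide 4.

**Further compounds**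

F1 | step 6 | 5,7-dimethoxy-2-methyl-4H-chromen-4-one | Cc1cc(=O)c2c(OC)cc(OC)cc2o1
F2 | step 6 | 5,7-dimethoxy-2-tritriacontyl-4H-chromen-4-one | CCCCCCCCCCCCCCCCCCCCCCCCCCCCCCCCCc1cc(=O)c2c(OC)cc(OC)cc2o1
F3 | step 3 | 6-methyl-4-oxo-4H-pyran-2-carboxylic acid | CC1=CC(=O)C=C(C(=O)O)O1
F4 | step 1 | dotriacontan-1-ol | CCCCCCCCCCCCCCCCCCCCCCCCCCCCCCCCO
A1 | direct plan | tetratriacontanoic acid | CCCCCCCCCCCCCCCCCCCCCCCCCCCCCCCCCC(=O)O
A2 | direct plan | 1-(2,6-dihydroxy-4-methoxyphenyl)ethan-1-one | CC(=O)c1c(O)cc(OC)cc1O
A3 | direct plan | 2-acetyl-3-hydroxy-5-methoxyphenyl tetratriacontanoate | CCCCCCCCCCCCCCCCCCCCCCCCCCCCCCCCCC(=O)Oc1cc(OC)cc(O)c1C(C)=O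
A4 | direct plan | 1-(2,6-dihydroxy-4-methoxyphenyl)hexatriacontane-1,3-dione | CCCCCCCCCCCCCCCCCCCCCCCCCCCCCCCCCC(=O)CC(=O)c1c(O)cc(OC)cc1O
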